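**Assumptions:** the side chain is 10-phenyldecyl. Catalyst control in Step 8 is assumed to give the (4R,6S) diastereomer with (S,S)-ProPhenol. If the other diastereomer forms, the (R,R)-ligand is used.

## Retrosynthetic overview
1. The target is (3aR,5S,6aR)-5,6a-dimethyl-5-(10-phenyldecyl)tetrahydrofuro[3,2-b]furan-2-one. The THF ring is closed last by 5-exo oxa-Michael addition of a tertiary C–OH onto a γ,γ-disubstituted butenolide (13). Cis-ring fusion then fixes the CH–O stereocentre.
2. Butenolide 13 comes from Lindlar reduction and lactonisation of a tertiary propargylic alcohol ester (12). The quaternary lactone carbon and the C–C bond to the propiolate unit are formed by a new catalytic asymmetric alkynylation of β-hydroxy methyl ketone 10 (key new step).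
3. Ketone 10 comes from acid 9 (MeLi), from 1,3-diol 8 (TEMPO oxidation), from Sharpless epoxidation and Red-Al opening of (E)-allylic alcohol 6. That sequence sets the C(Me)(alkyl)–O tertiary carbinol.
4. Allylic alcohol 6 is made from alkyne 5 by methylalumination and CH2O capture. Alkyne 5 is built from 1,10-dibromodecane, PhMgBr and acetylide.

## Route

**Step 1**
Reactants: 1 (1,10-dibromodecane, 3 equiv); 2 (phenylmagnesium bromide)
Product: 3 (10-bromodecyl)benzene
Conditions: Li2CuCl4 (5 mol%), THF, –10 → 0 °C
Reagents that add atoms: none (the phenyl comes from 2)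
Why: Cu-catalysed Kumada-type alkyl–aryl coupling; excess dibromide favours mono-arylation; no stereocentres.

**Step 2**
Reactants: 3; 4 (lithium acetylide–ethylenediamine complex)
Product: 5 (12-phenyldodec-1-yne)
Conditions: DMSO, rt
Reagents that add atoms: none (the acetylide comes from 4)
Why: SN2 alkylation of an acetylide with a primary bromide.

**Step 3**
Reactants: 5
Product: 6 ((2E)-3-methyl-13-phenyltridec-2-en-1-ol)
Conditions: Me3Al, cat. Cp2ZrCl2, ClCH2CH2Cl, 0 °C → rt; then n-BuLi, –78 °C; then CH2O (cracked from paraformaldehyde), THF, –78 °C → rt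
Reagents that add atoms: trimethylaluminium C[Al](C)C (adds Me); formaldehyde C=O (adds CH2OH)
Why: Zr-catalysed methylalumination is syn, so Me and Al end up cis, giving the E-trisubstituted alkenylalane; its ate complex adds to CH2O to give the allylic alcohol.

**Step 4**
Reactants: 6
Product: 7 ([(2S,3S)-3-methyl-3-(10-phenyldecyl)oxiran-2-yl]methanol)
Conditions: Ti(OiPr)4 (10 mol%), L-(+)-DET (12 mol%), TBHP (2 equiv, decane), 4 Å MS, CH2Cl2, –20 °C
Reagents that add atoms: tert-butyl hydroperoxide CC(C)(C)OO (supplies the epoxide O)
Why: Sharpless asymmetric epoxidation; L-(+)-DET on an E-allylic alcohol gives the (2S,3S) epoxide, which fixes the future C1 (S) carbinol centre.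

**Step 5**
Reactants: 7
Product: 8 ((3S)-3-methyl-13-phenyltridecane-1,3-diol)
Conditions: Red-Al (3 equiv), THF, 0 °C → rt
Reagents that add atoms: none (hydride only)
Why: Red-Al delivers hydride regioselectively to C2, giving the 1,3-diol; the C3–O bond is never broken, so the tertiary stereocentre is retained.

**Step 6**
Reactants: 8
Product: 9 ((3S)-3-hydroxy-3-methyl-13-phenyltridecanoic acid)
Conditions: TEMPO (10 mol%), NaClO2 (3 equiv), NaOCl (2 mol%), MeCN / pH 6.7 phosphate buffer, 35 °C
Reagents that add atoms: sodium chlorite [Na+].[O-]Cl=O (oxygen source)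
Why: TEMPO/chlorite oxidation of the primary alcohol to the acid (Zhao–Grabowski type); the tertiary carbinol is inert and nothing epimerisable is touched.

**Step 7**
Reactants: 9
Product: 10 ((4S)-4-hydroxy-4-methyl-14-phenyltetradecan-2-one)
Conditions: MeLi (3.5 equiv), THF, –20 °C → rt; quench aq. NH4Cl
Reagents that add atoms: methyllithium C[Li] (adds the acetyl CH3)
Why: carboxylic acid plus MeLi gives a methyl ketone through the stable dilithio gem-diolate, which avoids over-addition; the carbinol stereocentre is unaffected.

**Step 8**
Reactants: 10; 11 (ethyl propiolate, 3 equiv)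
Product: 12 (ethyl (4R,6S)-4,6-dihydroxy-4,6-dimethyl-16-phenylhexadec-2-ynoate)
Conditions: (S,S)-ProPhenol (10 mol%), Me2Zn (3 equiv), Ph3P=S (20 mol%), toluene, 4 °C, 48 h
Reagents that add atoms: none (propiolate is compound 11)
Why: Proposed new method: catalytic asymmetric alkynylation of an aliphatic methyl ketone.
- The dinuclear Zn–ProPhenol catalyst deprotonates ethyl propiolate to give a Zn acetylide on one Zn.
- The second Zn binds the β-tertiary alkoxide and the ketone C=O as a six-membered chelate, so the hydroxyl acts as a second anchor that differentiates CH3 from CH2R.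
- The acetylide is delivered to one diastereotopic face, creating the quaternary C4 (R) centre relative to the preset C6 (S) centre.
- The closest known reactions are ProPhenol alkynylation of aldehydes and ynones, and hydroxy-ketone-directed ProPhenol aldol chemistry.
- The ligand controls the outcome, not the weak 1,3-induction from C6.

**Step 9**
Reactants: 12
Product: 13 ((5R)-5-[(2S)-2-hydroxy-2-methyl-12-phenyldodecyl]-5-methylfuran-2(5H)-one)
Conditions: H2 (1 atm), Lindlar catalyst, quinoline, EtOAc, rt; then PPTS (10 mol%), CH2Cl2, rt
Reagents that add atoms: none (H2 adds hydrogen only; EtOH is lost)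
Why: Z-selective alkyne semi-hydrogenation, then 5-exo lactonisation of the C4 tertiary OH onto the Z-enoate (γ-hydroxy-Z-enoate → butenolide); this forms the lactone ring and no stereocentre is altered.

**Step 10**
Reactants: 13
Product: 14 (target, (3aR,5S,6aR)-5,6a-dimethyl-5-(10-phenyldecyl)tetrahydrofuro[3,2-b]furan-2(3H)-one)
Conditions: t-BuOK (10 mol%), THF, 0 °C, 2 h
Reagents that add atoms: none (isomerisation)
Why: intramolecular 5-exo-trig oxa-Michael addition of the tertiary alkoxide to the butenolide β-carbon, assisted by the gem-disubstituent effect. Only cis ring fusion is accessible, so the new CH–O centre is fixed as (R) by the γ-quaternary (R) centre. C1 and C2 are not touched; retro-Michael cleaves only the new C–O bond.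

## Compound list
1 | 1,10-dibromodecane | BrCCCCCCCCCCBr | starting material
2 | phenylmagnesium bromide | Br[Mg]c1ccccc1 | starting material
3 | (10-bromodecyl)benzene | BrCCCCCCCCCCc1ccccc1 | intermediate
4 | lithium acetylide–ethylenediamine complex | [Li]C#C.NCCN | starting material
5 | 12-phenyldodec-1-yne | C#CCCCCCCCCCCc1ccccc1 | intermediate
6 | (2E)-3-methyl-13-phenyltridec-2-en-1-ol | OC/C=C(\C)CCCCCCCCCCc1ccccc1 | intermediate
7 | [(2S,3S)-3-methyl-3-(10-phenyldecyl)oxiran-2-yl]methanol | OC[C@@H]1O[C@@]1(C)CCCCCCCCCCc1ccccc1 | intermediate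
8 | (3S)-3-methyl-13-phenyltridecane-1,3-diol | C[C@](O)(CCCCCCCCCCc1ccccc1)CCO | intermediate
9 | (3S)-3-hydroxy-3-methyl-13-phenyltridecanoic acid | C[C@](O)(CCCCCCCCCCc1ccccc1)CC(=O)O | intermediate
10 | (4S)-4-hydroxy-4-methyl-14-phenyltetradecan-2-one | C[C@](O)(CCCCCCCCCCc1ccccc1)CC(C)=O | intermediate
11 | ethyl propiolate | C#CC(=O)OCC | starting material
12 | ethyl (4R,6S)-4,6-dihydroxy-4,6-dimethyl-16-phenylhexadec-2-ynoate | C[C@](O)(CCCCCCCCCCc1ccccc1)C[C@@](C)(O)C#CC(=O)OCC | intermediate
13 | (5R)-5-[(2S)-2-hydroxy-2-methyl-12-phenyldodecyl]-5-methylfuran-2(5H)-one | C[C@](O)(CCCCCCCCCCc1ccccc1)C[C@@]2(C)OC(=O)C=C2 | intermediate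
14 | Plakortolide ether, (3aR,5S,6aR)-5,6a-dimethyl-5-(10-phenyldecyl)tetrahydrofuro[3,2-b]furan-2(3H)-one | C[C@]1(CCCCCCCCCCc2ccccc2)C[C@@]2(C)OC(=O)C[C@H]2O1 | target

## Totals
Total steps: 10. Longest linear sequence: 10 (1 → 3 → 5 → 6 → 7 → 8 → 9 → 10 → 12 → 13 → 14). Compounds 2, 4 and 11 enter convergently.

## Three steps most likely to fail
1. **Step 8 (proposed new ProPhenol alkynylation).** Dialkyl methyl ketones are poorly differentiated, and retro-aldol of the Zn β-alkoxy ketone or low dr are possible.
   - Fallback: protect C6–OH as TES ether and add LiC≡CCO2Et (CeCl3, –78 °C) to the ketone. Accept the non-selective mixture and separate the diastereomers at the butenolide stage (13) by chromatography. This replaces catalyst control with substrate control plus separation.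
2. **Step 10 (oxa-Michael).** The equilibrium may be unfavourable for a strained cis-bicyclic tertiary ether, or base may cause retro-Michael or decomposition.
   - Fallback: epoxidise butenolide 13 (TBHP, DBU). Open the epoxide 5-exo at Cb with the tertiary OH (CSA, CH2Cl2). Then remove the resulting α-OH by acetylation and SmI2 reduction (or Barton–McCombie deoxygenation).
3. **Step 7 (MeLi on the β-hydroxy acid).** Insolubility of the poly-anion, incomplete conversion or retro-aldol on work-up are possible.
   - Fallback: from diol 8, oxidise selectively to the aldehyde (TEMPO/PhI(OAc)2). Add MeMgBr (3 equiv), then oxidise the secondary alcohol (DMP) to give ketone 10.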